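**Plan**
Retrosynthesis: the C8–prenyl bond is traced back to a 5-O-prenyl ether (Claisen–Cope relay); ring C is then cut at O1–C8a and C4–C4a, the chain at C3–C4 (Claisen condensation), and the B-ring chroman at its C–C and C–O bonds to a C5 alcohol.
Enabling feature: O1–C2–C3–C4 is a 3-aryl-3-hydroxypropanoate chain that bridges the adjacent A-ring carbons C8a and C4a, and C4a lies next to the C5 oxygen, which is the polarity pattern of a 3-alkoxyaryne opened by an O-nucleophile.
Forward: the B-ring chroman is built first, the chain is extended to the β-keto ester and reduced; separately phloroglucinol is turned into the o-silylaryl triflate; the two halves are joined and ring C closed in one operation; the A-ring prenyl group comes last.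
Stereochemistry: the only stereocentre (C2, S) is set by Ru–(R)-BINAP hydrogenation of the β-keto ester; its C–O bond is not broken afterwards and all later steps avoid strongly basic media that would open the flavanone.

Key step: step 7

Assumption: a neutral aliphatic hydroxyl would only give O–H insertion with an aryne, so the alkoxide is preformed in step 7; the transient sp3 centre of dienones 21 and 22 forms as both epimers, which converge on 23.

**Step 1**
Reactants: 1 4'-hydroxyacetophenone; 2 2-methylbut-3-en-2-ol
Product: 4 1-(2,2-dimethylchroman-6-yl)ethan-1-one, via ortho-prenylphenol 3 (not isolated)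
Conditions: Amberlyst 15, 1,2-dichloroethane, 70 °C, slow addition of 2
Reagents that add atoms: none
Why: Acid-catalysed Friedel–Crafts prenylation ortho to the phenol (para position blocked) followed by Markovnikov hydroalkoxylation of the trisubstituted alkene should close the 2,2-dimethylchroman in one pot, a standard phenol/tertiary allylic alcohol chroman annulation.

**Step 2**
Reactants: 4 1-(2,2-dimethylchroman-6-yl)ethan-1-one; 5 dimethyl carbonate
Product: 6 methyl 3-(2,2-dimethylchroman-6-yl)-3-oxopropanoate
Conditions: NaH (2.5 equiv), (MeO)2CO (4 equiv), toluene, reflux; 1 M HCl quench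
Reagents that add atoms: none
Why: Crossed Claisen condensation of the methyl ketone enolate with dimethyl carbonate, driven by irreversible deprotonation of the β-keto ester, is routine for aryl methyl ketones.

**Step 3**
Reactants: 6 methyl 3-(2,2-dimethylchroman-6-yl)-3-oxopropanoate
Product: 7 methyl (3S)-3-(2,2-dimethylchroman-6-yl)-3-hydroxypropanoate
Conditions: H2 (50 bar), [RuCl(p-cymene)((R)-BINAP)]Cl (0.5 mol%), MeOH, 50 °C
Reagents that add atoms: none
Why: Noyori asymmetric hydrogenation of a β-keto ester, in which chelation of both carbonyls to the (R)-BINAP–Ru centre fixes the face that accepts hydride; for a 3-aryl substrate this face corresponds to the (S)-carbinol.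

**Step 4**
Reactants: 8 phloroglucinol
Product: 9 3,5-bis(methoxymethoxy)phenol
Conditions: MOMCl (2.1 equiv), i-Pr2NEt (2.3 equiv), DMF, 0 °C → rt; chromatography
Reagents that add atoms: chloromethyl methyl ether, COCCl
Why: Williamson-type O-alkylation (MOM protection) with two equivalents should make the bis-ether the main component of a statistical mixture, from which it is separated while the mono- and tris-ethers are recycled.

**Step 5**
Reactants: 9 3,5-bis(methoxymethoxy)phenol
Product: 10 2-bromo-3,5-bis(methoxymethoxy)phenol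
Conditions: NBS (1.0 equiv), CH2Cl2, −78 → −40 °C
Reagents that add atoms: N-bromosuccinimide, O=C1CCC(=O)N1Br
Why: Electrophilic aromatic bromination of a highly activated phenol at low temperature should favour the position ortho to the free OH (C2 and C6 are equivalent), which is less hindered than C4 between the two MOM ethers, and one equivalent of NBS limits polybromination.

**Step 6**
Reactants: 10 2-bromo-3,5-bis(methoxymethoxy)phenol
Product: 13 3,5-bis(methoxymethoxy)-2-(trimethylsilyl)phenyl trifluoromethanesulfonate, via aryl trimethylsilyl ether 11 (not isolated), via lithium 2-silylphenoxide 12 (not isolated)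
Conditions: HMDS, THF, 65 °C, then evaporation; n-BuLi (1.1 equiv), THF, −100 °C; Tf2O (1.2 equiv), −100 → −78 °C; NaHCO3 work-up
Reagents that add atoms: hexamethyldisilazane, C[Si](C)(C)N[Si](C)(C)C; trifluoromethanesulfonic anhydride, O=S(=O)(OS(=O)(=O)C(F)(F)F)C(F)(F)F
Why: O-silylation, bromine–lithium exchange and anionic 1,3 O→C silyl migration (retro-Brook rearrangement) place the silyl group on the former C–Br carbon, and the phenoxide released is trapped by Tf2O, the standard entry to o-silylaryl triflates.

**Step 7**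
Reactants: 7 methyl (3S)-3-(2,2-dimethylchroman-6-yl)-3-hydroxypropanoate; 13 3,5-bis(methoxymethoxy)-2-(trimethylsilyl)phenyl trifluoromethanesulfonate
Product: 16 (2S)-2-(2,2-dimethylchroman-6-yl)-5,7-bis(methoxymethoxy)chroman-4-one, via sodium alkoxide 14 (not isolated), via 3,5-bis(methoxymethoxy)benzyne 15 (not isolated)
Conditions: NaH (1.0 equiv), THF, 0 °C; then 13 (1.3 equiv), KF/18-crown-6 (2 equiv), 0 °C → rt; pH 7 buffer at 0 °C
Reagents that add atoms: none
Why: Proposed new method: fluoride unmasks benzyne 15 from 13, the preformed alkoxide 14 adds to the aryne carbon remote from the flanking OMOM group (future C8a), and the aryl anion thus generated at C4a, inductively stabilised by the neighbouring oxygen, attacks the ester carbonyl and expels methoxide. The closest known reaction type is the fluoride-induced annulation of arynes with methyl salicylates to xanthones (O-arylation, then acyl substitution by the aryl anion); an aliphatic β-alkoxide with enolisable α-hydrogens has not been used in this way. The pyranone ring closes by 6-exo-trig attack of the aryl anion on the ester. No stereocentre is created, and since the C2–O bond of 7 stays intact the (S) configuration is carried into 16. The step needs C–O formation at the aryne carbon meta to the 3-alkoxy group, which the distortion of a 3-alkoxyaryne should secure, and it needs acylation to outrun protonation of the aryl anion, β-elimination and retro-aldol cleavage, for which the proton-free medium, the low temperature and the short anion–ester distance are relied on. The expelled methoxide is expected to be silylated by Me3SiF or by unreacted 13, which returns fluoride and spares the base-sensitive flavanone from ring opening.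

**Step 8**
Reactants: 16 (2S)-2-(2,2-dimethylchroman-6-yl)-5,7-bis(methoxymethoxy)chroman-4-one
Product: 17 (2S)-2-(2,2-dimethylchroman-6-yl)-5,7-dihydroxychroman-4-one
Conditions: 2 M HCl, MeOH, 40 °C
Reagents that add atoms: none
Why: Acid-catalysed acetal exchange with methanol (MOM cleavage) should remove both ethers while the aryl tert-alkyl ether of the B ring and the flavanone ring are inert to dilute acid, so C2 is untouched.

**Step 9**
Reactants: 17 (2S)-2-(2,2-dimethylchroman-6-yl)-5,7-dihydroxychroman-4-one
Product: 18 (2S)-2-(2,2-dimethylchroman-6-yl)-5-hydroxy-4-oxochroman-7-yl acetate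
Conditions: Ac2O (1.05 equiv), pyridine, 0 °C
Reagents that add atoms: acetic anhydride, CC(=O)OC(C)=O
Why: O-Acylation should be selective for the 7-OH because the 5-OH is held in a hydrogen bond to the C4 carbonyl and is far less nucleophilic.

**Step 10**
Reactants: 18 (2S)-2-(2,2-dimethylchroman-6-yl)-5-hydroxy-4-oxochroman-7-yl acetate; 19 3-methylbut-2-en-1-ol
Product: 20 (2S)-2-(2,2-dimethylchroman-6-yl)-5-[(3-methylbut-2-en-1-yl)oxy]-4-oxochroman-7-yl acetate
Conditions: PPh3, DIAD, THF, 0 °C → rt
Reagents that add atoms: none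
Why: The Mitsunobu reaction alkylates the chelated but sufficiently acidic 5-OH with the primary allylic alcohol under neutral conditions that cannot open the flavanone.

**Step 11**
Reactants: 20 (2S)-2-(2,2-dimethylchroman-6-yl)-5-[(3-methylbut-2-en-1-yl)oxy]-4-oxochroman-7-yl acetate
Product: 23 (2S)-2-(2,2-dimethylchroman-6-yl)-5-hydroxy-8-(3-methylbut-2-en-1-yl)-4-oxochroman-7-yl acetate, via C6 dienone 21 (not isolated), via C8 dienone 22 (not isolated)
Conditions: Eu(fod)3 (10 mol%), CHCl3, 60 °C, sealed tube
Reagents that add atoms: none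
Why: Eu(III)-promoted aromatic Claisen rearrangement should carry the allyl unit to C6 with allylic inversion and a Cope shift should relay it to C8 as a prenyl group before tautomerisation restores the phenol (Claisen–Cope sequence), the Lewis acid bound at the C4/C5 oxygens lowering the temperature enough for the para product to dominate.

**Step 12**
Reactants: 23 (2S)-2-(2,2-dimethylchroman-6-yl)-5-hydroxy-8-(3-methylbut-2-en-1-yl)-4-oxochroman-7-yl acetate
Product: 24 euchrenone a16, (2S)-2-(2,2-dimethylchroman-6-yl)-5,7-dihydroxy-8-(3-methylbut-2-en-1-yl)chroman-4-one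
Conditions: NH4OAc (10 equiv), MeOH–H2O (4:1), rt
Reagents that add atoms: none
Why: Near-neutral solvolysis of the aryl acetate should free the 7-OH without the strongly basic medium that would open the flavanone to the chalcone and erode C2.

**Compound list**
1 | 4'-hydroxyacetophenone | CC(=O)c1ccc(O)cc1 | starting material
2 | 2-methylbut-3-en-2-ol | CC(C)(O)C=C | starting material
3 | 1-[4-hydroxy-3-(3-methylbut-2-en-1-yl)phenyl]ethan-1-one (formed in the flask) | CC(=O)c1ccc(O)c(CC=C(C)C)c1 | intermediate
4 | 1-(2,2-dimethylchroman-6-yl)ethan-1-one | CC(=O)c1ccc2c(c1)CCC(C)(C)O2 | intermediate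
5 | dimethyl carbonate | COC(=O)OC | starting material
6 | methyl 3-(2,2-dimethylchroman-6-yl)-3-oxopropanoate | COC(=O)CC(=O)c1ccc2c(c1)CCC(C)(C)O2 | intermediate
7 | methyl (3S)-3-(2,2-dimethylchroman-6-yl)-3-hydroxypropanoate | COC(=O)C[C@H](O)c1ccc2c(c1)CCC(C)(C)O2 | intermediate
8 | phloroglucinol | Oc1cc(O)cc(O)c1 | starting material
9 | 3,5-bis(methoxymethoxy)phenol | COCOc1cc(O)cc(OCOC)c1 | intermediate
10 | 2-bromo-3,5-bis(methoxymethoxy)phenol | COCOc1cc(O)c(Br)c(OCOC)c1 | intermediate
11 | [2-bromo-3,5-bis(methoxymethoxy)phenoxy]trimethylsilane (formed in the flask) | COCOc1cc(O[Si](C)(C)C)c(Br)c(OCOC)c1 | intermediate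
12 | lithium 3,5-bis(methoxymethoxy)-2-(trimethylsilyl)phenoxide (formed in the flask) | [Li+].COCOc1cc([O-])c([Si](C)(C)C)c(OCOC)c1 | intermediate
13 | 3,5-bis(methoxymethoxy)-2-(trimethylsilyl)phenyl trifluoromethanesulfonate | COCOc1cc(OCOC)c([Si](C)(C)C)c(OS(=O)(=O)C(F)(F)F)c1 | intermediate
14 | sodium (1S)-1-(2,2-dimethylchroman-6-yl)-3-methoxy-3-oxopropan-1-olate (formed in the flask) | [Na+].COC(=O)C[C@H]([O-])c1ccc2c(c1)CCC(C)(C)O2 | intermediate
15 | 3,5-bis(methoxymethoxy)benzyne (formed in the flask) | COCOC1=CC(OCOC)=CC#C1 | intermediate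
16 | (2S)-2-(2,2-dimethylchroman-6-yl)-5,7-bis(methoxymethoxy)chroman-4-one | COCOc1cc(OCOC)c2c(c1)O[C@H](c1ccc3c(c1)CCC(C)(C)O3)CC2=O | intermediate
17 | (2S)-2-(2,2-dimethylchroman-6-yl)-5,7-dihydroxychroman-4-one | Oc1cc(O)c2c(c1)O[C@H](c1ccc3c(c1)CCC(C)(C)O3)CC2=O | intermediate
18 | (2S)-2-(2,2-dimethylchroman-6-yl)-5-hydroxy-4-oxochroman-7-yl acetate | CC(=O)Oc1cc(O)c2c(c1)O[C@H](c1ccc3c(c1)CCC(C)(C)O3)CC2=O | intermediate
19 | 3-methylbut-2-en-1-ol (prenol) | CC(C)=CCO | starting material
20 | (2S)-2-(2,2-dimethylchroman-6-yl)-5-[(3-methylbut-2-en-1-yl)oxy]-4-oxochroman-7-yl acetate | CC(=O)Oc1cc(OCC=C(C)C)c2c(c1)O[C@H](c1ccc3c(c1)CCC(C)(C)O3)CC2=O | intermediate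
21 | (2S)-2-(2,2-dimethylchroman-6-yl)-6-(2-methylbut-3-en-2-yl)-4,5-dioxo-3,4,5,6-tetrahydro-2H-chromen-7-yl acetate (C6 epimers, formed in the flask) | CC(=O)OC1=CC2=C(C(=O)C[C@@H](c3ccc4c(c3)CCC(C)(C)O4)O2)C(=O)C1C(C)(C)C=C | intermediate
22 | (2S)-2-(2,2-dimethylchroman-6-yl)-8-(3-methylbut-2-en-1-yl)-4,5-dioxo-3,4,5,8-tetrahydro-2H-chromen-7-yl acetate (C8 epimers, formed in the flask) | CC(=O)OC1=CC(=O)C2=C(O[C@H](c3ccc4c(c3)CCC(C)(C)O4)CC2=O)C1CC=C(C)C | intermediate
23 | (2S)-2-(2,2-dimethylchroman-6-yl)-5-hydroxy-8-(3-methylbut-2-en-1-yl)-4-oxochroman-7-yl acetate | CC(=O)Oc1cc(O)c2c(c1CC=C(C)C)O[C@H](c1ccc3c(c1)CCC(C)(C)O3)CC2=O | intermediate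
24 | euchrenone a16, (2S)-2-(2,2-dimethylchroman-6-yl)-5,7-dihydroxy-8-(3-methylbut-2-en-1-yl)chroman-4-one | CC(C)=CCc1c(O)cc(O)c2c1O[C@H](c1ccc3c(c1)CCC(C)(C)O3)CC2=O | target

**Step count**
Total: 12 steps. Longest linear sequence: 9 steps (steps 1–3 then 7–12, or equally steps 4–6 then 7–12).

**Steps most likely to fail**

Step 7. The aryl anion may be protonated (for instance by 1,5-proton transfer from the α-CH2) before it acylates, the alkoxide may undergo β-elimination or retro-aldol cleavage, or residual base may open the flavanone and erode C2. The fallback uses known chemistry, sets out from 6 and 10 and returns at 16. Keto ester 6 is hydrogenated with the (S)-BINAP catalyst to methyl (3R)-3-(2,2-dimethylchroman-6-yl)-3-hydroxypropanoate F1. Mitsunobu etherification of F1 with bromophenol 10 (PPh3, DIAD, toluene, 0 °C) forms the C2–O1 bond with inversion and gives methyl (3S)-3-[2-bromo-3,5-bis(methoxymethoxy)phenoxy]-3-(2,2-dimethylchroman-6-yl)propanoate F2. Bromine–lithium exchange (n-BuLi, THF, −100 °C) and Parham cyclisation of the aryllithium onto the ester then close C4–C4a to give 16.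

Step 5. Bromination may occur at C4 between the two MOM ethers, or go on to dibromides, leaving a mixture that cannot be carried forward. The fallback replaces steps 5 and 6, sets out from 9 and returns at 13, and installs silicon by directed ortho-metalation instead. Phenol 9 and isopropyl isocyanate (cat. Et3N, CH2Cl2) give 3,5-bis(methoxymethoxy)phenyl isopropylcarbamate F3. TBSOTf/TMEDA in Et2O converts F3 in the flask into 3,5-bis(methoxymethoxy)phenyl N-(tert-butyldimethylsilyl)-N-isopropylcarbamate F4. Lithiation with n-BuLi/TMEDA at −78 °C, at the position flanked by the carbamate and a MOM ether, and a TMSCl quench give 3,5-bis(methoxymethoxy)-2-(trimethylsilyl)phenyl N-(tert-butyldimethylsilyl)-N-isopropylcarbamate F5. Aqueous work-up removes the N-silyl group to leave 3,5-bis(methoxymethoxy)-2-(trimethylsilyl)phenyl isopropylcarbamate F6. DBU/Et2NH in MeCN at 40 °C releases 3,5-bis(methoxymethoxy)-2-(trimethylsilyl)phenol F7, which is triflated in the same pot with PhNTf2 to give 13.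

Step 11. The sigmatropic relay may stop at the C6 1,1-dimethylallyl stage, or the prenyl ether may ionise under the Lewis acid, so that C8 selectivity is poor. The fallback replaces steps 8–12, sets out from 16 and returns at 24, and makes the C8–C bond by cross-coupling. Iodination of 16 (NIS, DMF, rt) is expected at C8, para to the 5-alkoxy group, giving (2S)-2-(2,2-dimethylchroman-6-yl)-8-iodo-5,7-bis(methoxymethoxy)chroman-4-one F8. Stille coupling with tributyl(3-methylbut-2-en-1-yl)stannane (Pd(PPh3)4, DMF, 90 °C) gives (2S)-2-(2,2-dimethylchroman-6-yl)-5,7-bis(methoxymethoxy)-8-(3-methylbut-2-en-1-yl)chroman-4-one F9. Brief MOM cleavage (HCl, MeOH, rt) then gives 24.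

**Further compounds**
F1 | step 7 | methyl (3R)-3-(2,2-dimethylchroman-6-yl)-3-hydroxypropanoate | COC(=O)C[C@@H](O)c1ccc2c(c1)CCC(C)(C)O2
F2 | step 7 | methyl (3S)-3-[2-bromo-3,5-bis(methoxymethoxy)phenoxy]-3-(2,2-dimethylchroman-6-yl)propanoate | COC(=O)C[C@H](Oc1cc(OCOC)cc(OCOC)c1Br)c1ccc2c(c1)CCC(C)(C)O2
F3 | step 5 | 3,5-bis(methoxymethoxy)phenyl isopropylcarbamate | COCOc1cc(OCOC)cc(OC(=O)NC(C)C)c1
F4 | step 5 | 3,5-bis(methoxymethoxy)phenyl N-(tert-butyldimethylsilyl)-N-isopropylcarbamate | COCOc1cc(OCOC)cc(OC(=O)N(C(C)C)[Si](C)(C)C(C)(C)C)c1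
F5 | step 5 | 3,5-bis(methoxymethoxy)-2-(trimethylsilyl)phenyl N-(tert-butyldimethylsilyl)-N-isopropylcarbamate | COCOc1cc(OCOC)c([Si](C)(C)C)c(OC(=O)N(C(C)C)[Si](C)(C)C(C)(C)C)c1
F6 | step 5 | 3,5-bis(methoxymethoxy)-2-(trimethylsilyl)phenyl isopropylcarbamate | COCOc1cc(OCOC)c([Si](C)(C)C)c(OC(=O)NC(C)C)c1
F7 | step 5 | 3,5-bis(methoxymethoxy)-2-(trimethylsilyl)phenol | COCOc1cc(OCOC)c([Si](C)(C)C)c(O)c1
F8 | step 11 | (2S)-2-(2,2-dimethylchroman-6-yl)-8-iodo-5,7-bis(methoxymethoxy)chroman-4-one | COCOc1cc(OCOC)c2c(c1I)O[C@H](c1ccc3c(c1)CCC(C)(C)O3)CC2=O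
F9 | step 11 | (2S)-2-(2,2-dimethylchroman-6-yl)-5,7-bis(methoxymethoxy)-8-(3-methylbut-2-en-1-yl)chroman-4-one | COCOc1cc(OCOC)c2c(c1CC=C(C)C)O[C@H](c1ccc3c(c1)CCC(C)(C)O3)CC2=O
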